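The route rests on opening ring A'' of the genkwanin half at C8''–C8a'' and C4a''–C5''. The substituent run C5''–OH, C6''–aryl, C7''–OMe, C8''–H around that ring is the imprint of a 2-aryl-1,3-dioxygenated butadiene on the C4a''=C8a'' bond of a 4-pyranone. In one operation a silyl ketene acetal diene and a 5-sulfinyl-4-pyranone combine and lose MeOSiMe3 and ArSOH. This should give the complete genkwanin core with free 5''-OH, 7''-OMe and the crowded C8–C6'' biaryl bond already in place. The diene carries a 4-methoxy-2,6-bis(methoxymethoxy)phenyl group, the future ring A. Its local symmetry leaves no regiochemical choice when ring C of the acacetin half is added afterwards.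

Key step: step 11

Numbering: unprimed locants belong to the acacetin half (rings A and C, ring B primed). Double-primed locants belong to the genkwanin half (rings A'' and C'', ring B'' triple-primed). Monoflavone intermediates are named with ordinary flavone locants.

Assumption: the target SMILES carries no descriptor for the hindered C8–C6'' axis, so the biflavone is made as the racemic mixture of atropisomers. All sulfoxides are racemic.

Design remarks:
- Ring A is constitutionally symmetric about the line C8···C5 as long as the oxygens on C7 and C8a carry the same group.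
- Two MOM ethers there and a methyl ether on the C5 oxygen make the lithiation site unique and make the two open ring carbons equivalent in the later acetylation.
- With this pattern only the C8a oxygen can close ring C. A free or labile C5 oxygen would open the way to the 6-linked isomer.
- The methyl ether is removed last, when it has become the peri-methoxy group beside the C4 carbonyl.
- The chelated 5''-OH set free by the key step is left unprotected, because the aroylation is run on the polyanion.

Step 1
Reactants: 1 methyl p-tolyl sulfoxide (racemic)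
Product: 2 1-(p-tolylsulfinyl)propan-2-one
Conditions: 1 (2 equiv), LiN(iPr)2 (2 equiv), THF, −78 °C; EtOAc (1 equiv), −78 → 0 °C; aq NH4Cl (surplus 1 recovered)
Reagents that add atoms: ethyl acetate, CCOC(C)=O
Why: Claisen-type acylation of an α-sulfinyl carbanion by an ester, the standard entry to β-keto sulfoxides, in which the second equivalent of carbanion deprotonates the more acidic product and so protects it from further attack.

Step 2
Reactants: 2 1-(p-tolylsulfinyl)propan-2-one
Product: 3 4-(dimethylamino)-3-(p-tolylsulfinyl)but-3-en-2-one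
Conditions: Me2NCH(OMe)2 (1.3 equiv), toluene, 60 °C
Reagents that add atoms: N,N-dimethylformamide dimethyl acetal, COC(OC)N(C)C
Why: Condensation of an amide acetal with an active methylene group: the CH2 between C=O and S=O is by far the most acidic site, so the aminomethylene unit (the future C8a''–H) should enter there and not at the acetyl CH3.

Step 3
Reactants: 3 4-(dimethylamino)-3-(p-tolylsulfinyl)but-3-en-2-one; 4 4-(benzyloxy)benzoyl chloride
Product: 6 2-[4-(benzyloxy)phenyl]-5-(p-tolylsulfinyl)-4H-pyran-4-one, via diketone 5 (not isolated)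
Conditions: LiN(SiMe3)2 (2.2 equiv), THF, −78 °C; 4, −78 → 0 °C; then CF3CO2H (excess), rt
Reagents that add atoms: none
Why: Known 4-pyranone synthesis from enaminones: the α'-enolate of the vinylogous amide is C-acylated by the aroyl chloride (extra base takes up the acidic diketone), and acid then lets the enol oxygen displace Me2NH at the aminomethylene carbon by 6-endo addition–elimination, the aryl vinyl sulfoxide having no α-hydrogen for a Pummerer reaction.

Step 4
Reactants: 7 5-methoxyresorcinol
Product: 8 1-methoxy-3,5-bis(methoxymethoxy)benzene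
Conditions: MOMCl (2.5 equiv), iPr2NEt, CH2Cl2, 0 °C → rt
Reagents that add atoms: chloromethyl methyl ether, COCCl
Why: O-Alkylation of both phenols with a hard α-chloro ether (acetal protection) under amine base, which keeps C-alkylation of the electron-rich ring negligible.

Step 5
Reactants: 8 1-methoxy-3,5-bis(methoxymethoxy)benzene
Product: 10 2-[4-methoxy-2,6-bis(methoxymethoxy)phenyl]ethanol, via aryllithium 9 (not isolated)
Conditions: n-BuLi (1.1 equiv), THF, 0 °C → rt; ethylene oxide (3 equiv, THF solution), −78 °C → rt; H2O
Reagents that add atoms: ethylene oxide, C1CO1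
Why: Directed ortho-metalation takes place at the carbon between the two chelating MOM ethers, the strongest cooperative pair of directing groups on the ring, and the aryllithium opens ethylene oxide by SN2 attack.

Step 6
Reactants: 10 2-[4-methoxy-2,6-bis(methoxymethoxy)phenyl]ethanol
Product: 11 [4-methoxy-2,6-bis(methoxymethoxy)phenyl]acetic acid
Conditions: TEMPO (7 mol %), NaClO2 (2 equiv), NaOCl (2 mol %), MeCN/phosphate buffer pH 6.7, 35 °C; acidify to pH 4
Reagents that add atoms: sodium chlorite, [Na+].[O-]Cl=O
Why: TEMPO-catalysed oxidation to the aldehyde coupled with chlorite (Pinnick-type) oxidation to the acid in a near-neutral buffer, a protocol suited to 2-arylethanols with electron-rich rings because hypochlorite is present only in traces, and mild enough for the MOM acetals.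

Step 7
Reactants: 11 [4-methoxy-2,6-bis(methoxymethoxy)phenyl]acetic acid
Product: 12 methyl [4-methoxy-2,6-bis(methoxymethoxy)phenyl]acetate
Conditions: MeI, K2CO3, DMF, rt
Reagents that add atoms: iodomethane, CI
Why: Carboxylate SN2 alkylation gives the methyl ester without the acid of a Fischer esterification, which the MOM ethers would not tolerate.

Step 8
Reactants: 12 methyl [4-methoxy-2,6-bis(methoxymethoxy)phenyl]acetate
Product: 13 methyl 2-[4-methoxy-2,6-bis(methoxymethoxy)phenyl]-3-oxobutanoate
Conditions: LiN(iPr)2 (2.1 equiv), THF, −78 °C; AcCl (1.05 equiv), −78 °C; aq NH4Cl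
Reagents that add atoms: acetyl chloride, CC(=O)Cl
Why: Crossed Claisen C-acylation of a lithium ester enolate with an acid chloride, the surplus base converting the β-keto ester into its enolate at once so that it is not acylated twice; the new α-stereocentre is racemic, labile through the enol and erased in step 9.

Step 9
Reactants: 13 methyl 2-[4-methoxy-2,6-bis(methoxymethoxy)phenyl]-3-oxobutanoate
Product: 14 methyl 3-methoxy-2-[4-methoxy-2,6-bis(methoxymethoxy)phenyl]but-2-enoate (E/Z mixture)
Conditions: Me2SO4 (1.2 equiv), K2CO3, DMF, rt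
Reagents that add atoms: dimethyl sulfate, COS(=O)(=O)OC
Why: O-Alkylation of a β-keto ester enolate: a hard methyl donor, a potassium counter-ion and a dipolar aprotic solvent favour oxygen, and the α-carbon is shielded by the di-ortho-substituted aryl group, so the enol ether should dominate, whose geometry does not matter.

Step 10
Reactants: 14 methyl 3-methoxy-2-[4-methoxy-2,6-bis(methoxymethoxy)phenyl]but-2-enoate
Product: 15 1,3-dimethoxy-2-[4-methoxy-2,6-bis(methoxymethoxy)phenyl]-1-(trimethylsilyloxy)buta-1,3-diene
Conditions: LiN(iPr)2 (1.2 equiv), THF, −78 °C; Me3SiCl (1.5 equiv), −78 °C → rt; evaporate, pentane, filter under Ar; used at once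
Reagents that add atoms: chlorotrimethylsilane, C[Si](C)(C)Cl
Why: γ-Deprotonation of a β-methoxy enoate that has no α-hydrogen and O-silylation of the extended enolate, the standard preparation of Brassard-type dienes; both isomers of 14 converge because the former double bond becomes the central single bond of the diene.

Step 11
Reactants: 15 1,3-dimethoxy-2-[4-methoxy-2,6-bis(methoxymethoxy)phenyl]-1-(trimethylsilyloxy)buta-1,3-diene; 6 2-[4-(benzyloxy)phenyl]-5-(p-tolylsulfinyl)-4H-pyran-4-one
Product: 17 4'-benzyloxy-5-hydroxy-7-methoxy-6-[4-methoxy-2,6-bis(methoxymethoxy)phenyl]flavone, via cycloadduct 16 (not isolated)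
Conditions: 15 (2 equiv), toluene, 4 Å MS, 90 °C, sealed tube, Ar; then SiO2, CH2Cl2, rt
Reagents that add atoms: none
Why: Proposed new method: the nucleophilic CH2 terminus of 15 (C8'') attacks C6 of the pyranone (C8a''), the carbon that is β to both the ring carbonyl and the sulfinyl group, and the ketene acetal carbon (C5'') bonds to the sulfinyl-bearing carbon (C4a''), either in one asynchronous suprafacial [4+2] event or by Mukaiyama–Michael addition followed by capture of the silyloxycarbenium ion by the α-sulfinyl enolate, giving cis-fused 16. The closest known reaction types are the cycloaddition–aromatisation of 1,3-dioxygenated silyl ketene acetal dienes with halo- or sulfinylquinones and the Diels–Alder reactions of 3-sulfinyl- or 3-acylchromones that end in xanthones, whereas a monocyclic 4-pyranone as 2π partner and a 2-aryl diene of this bulk are new. Ring A'' closes as the six-membered carbocycle of this [4+2] addition across C4a''=C8a'', after which the C5'' mixed acetal loses MeOSiMe3, the sulfinyl group, cis to C8a''–H, leaves by thermal syn elimination as p-toluenesulfenic acid, and the cross-conjugated dienone enolises to the 5''-phenol. No stereocentre survives, since those of 16 and the sulfur centre are erased and the C8–C6'' axis is not yet stereogenic while ring A is symmetric. The selectivity needed is orientational (C8'' on C8a'', not on C4a'' or C2''), and matched polarity secures it, because both acceptors of 6 polarise the same carbon while C2'' is only singly activated and carries an aryl group. Small, flexible MOM groups at both ortho positions keep the diene faces as open as a tetra-ortho-substituted biaryl allows, and the surplus diene takes up the sulfenic acid.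

Step 12
Reactants: 17 4'-benzyloxy-5-hydroxy-7-methoxy-6-[4-methoxy-2,6-bis(methoxymethoxy)phenyl]flavone
Product: 18 4'-benzyloxy-6-(2,6-dihydroxy-4-methoxyphenyl)-5-hydroxy-7-methoxyflavone
Conditions: conc. HCl (cat.), MeOH/THF, 50 °C
Reagents that add atoms: none
Why: Acid-catalysed acetal exchange with methanol frees both phenols as dimethoxymethane departs, while aryl methyl ethers, the benzyl ether and the flavone are inert to dilute methanolic acid.

Step 13
Reactants: 18 4'-benzyloxy-6-(2,6-dihydroxy-4-methoxyphenyl)-5-hydroxy-7-methoxyflavone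
Product: 19 6-(3-acetyl-2,6-dihydroxy-4-methoxyphenyl)-4'-benzyloxy-5-hydroxy-7-methoxyflavone
Conditions: AcOH (5 equiv), BF3·OEt2, 70 °C; then H2O/MeOH, 60 °C (hydrolysis of the BF2 chelates)
Reagents that add atoms: acetic acid, CC(=O)O
Why: BF3-mediated Friedel–Crafts acylation of a phloroglucinol-type ring (Fries rearrangement returns any O-acetate to carbon): the two open carbons of ring A are equivalent, so only one constitution can form, the ketone is tied up as a BF2 chelate with the adjacent C8a–OH, ring A'' is deactivated by its carbonyl group, and the now stereogenic C8–C6'' axis arises as the racemate.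

Step 14
Reactants: 19 6-(3-acetyl-2,6-dihydroxy-4-methoxyphenyl)-4'-benzyloxy-5-hydroxy-7-methoxyflavone; 20 4-methoxybenzoyl chloride
Product: 21 1-[3-(4'-benzyloxy-5-hydroxy-7-methoxyflavon-6-yl)-2,4-dihydroxy-6-methoxyphenyl]-3-(4-methoxyphenyl)propane-1,3-dione
Conditions: LiN(SiMe3)2 (5.5 equiv), THF, −78 → −10 °C; 20 (1.05 equiv), −78 °C → rt; 1 M HCl
Reagents that add atoms: none
Why: Direct C-aroylation of the lithium polyanion (three phenoxides plus the ketone enolate), the one-flask variant of the Baker–Venkataraman route, in which the enolate carbon is the most reactive site and an ester formed by chance on the C8a oxygen would be carried to the same 1,3-diketone by acyl migration under the excess base.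

Step 15
Reactants: 21 1-[3-(4'-benzyloxy-5-hydroxy-7-methoxyflavon-6-yl)-2,4-dihydroxy-6-methoxyphenyl]-3-(4-methoxyphenyl)propane-1,3-dione
Product: 22 4'''-benzyloxy-5'',7-dihydroxy-4',5,7''-trimethoxy-8,6''-biflavone
Conditions: H2SO4 (cat.), AcOH, 80 °C
Reagents that add atoms: none
Why: Acid-catalysed cyclodehydration of an o-hydroxyaryl 1,3-diketone, the closing stage of the Baker–Venkataraman flavone synthesis: C8a–OH is the only free hydroxyl ortho to the acyl group because the C5 oxygen is methylated, so ring C must close towards C8a and the 8-linked isomer results.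

Step 16
Reactants: 22 4'''-benzyloxy-5'',7-dihydroxy-4',5,7''-trimethoxy-8,6''-biflavone
Product: 23 4''',5,5'',7-tetrahydroxy-4',7''-dimethoxy-8,6''-biflavone (CNP0253922.0)
Conditions: BCl3 (6 equiv), C6HMe5 (3 equiv), CH2Cl2, −78 → 0 °C; MeOH/H2O, rt
Reagents that add atoms: none
Why: Lewis-acid ether cleavage: BCl3 with pentamethylbenzene as cation trap removes the aryl benzyl ether at low temperature and, on warming, cleaves only the C5 methyl ether, which forms a six-membered boron chelate with the C4 carbonyl, while the unchelated 7''- and 4'-methyl ethers are left.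

Compound list
1 | methyl p-tolyl sulfoxide (racemic) | Cc1ccc(cc1)S(C)=O | starting material
2 | 1-(p-tolylsulfinyl)propan-2-one (racemic at S) | CC(=O)CS(=O)c1ccc(C)cc1 | intermediate
3 | 4-(dimethylamino)-3-(p-tolylsulfinyl)but-3-en-2-one (push–pull alkene, geometry labile) | CC(=O)C(=CN(C)C)S(=O)c1ccc(C)cc1 | intermediate
4 | 4-(benzyloxy)benzoyl chloride | O=C(Cl)c1ccc(OCc2ccccc2)cc1 | starting material
5 | 1-[4-(benzyloxy)phenyl]-5-(dimethylamino)-4-(p-tolylsulfinyl)pent-4-ene-1,3-dione | CN(C)C=C(C(=O)CC(=O)c1ccc(OCc2ccccc2)cc1)S(=O)c1ccc(C)cc1 | intermediate (not isolated)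
6 | 2-[4-(benzyloxy)phenyl]-5-(p-tolylsulfinyl)-4H-pyran-4-one (racemic at S) | Cc1ccc(cc1)S(=O)c1coc(-c2ccc(OCc3ccccc3)cc2)cc1=O | intermediate
7 | 5-methoxyresorcinol | COc1cc(O)cc(O)c1 | starting material
8 | 1-methoxy-3,5-bis(methoxymethoxy)benzene | COCOc1cc(OC)cc(OCOC)c1 | intermediate
9 | [4-methoxy-2,6-bis(methoxymethoxy)phenyl]lithium | [Li]c1c(OCOC)cc(OC)cc1OCOC | intermediate (not isolated)
10 | 2-[4-methoxy-2,6-bis(methoxymethoxy)phenyl]ethanol | OCCc1c(OCOC)cc(OC)cc1OCOC | intermediate
11 | [4-methoxy-2,6-bis(methoxymethoxy)phenyl]acetic acid | OC(=O)Cc1c(OCOC)cc(OC)cc1OCOC | intermediate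
12 | methyl [4-methoxy-2,6-bis(methoxymethoxy)phenyl]acetate | COC(=O)Cc1c(OCOC)cc(OC)cc1OCOC | intermediate
13 | methyl 2-[4-methoxy-2,6-bis(methoxymethoxy)phenyl]-3-oxobutanoate (racemic, largely enolised) | COC(=O)C(C(C)=O)c1c(OCOC)cc(OC)cc1OCOC | intermediate
14 | methyl 3-methoxy-2-[4-methoxy-2,6-bis(methoxymethoxy)phenyl]but-2-enoate (E/Z mixture) | COC(=O)C(=C(C)OC)c1c(OCOC)cc(OC)cc1OCOC | intermediate
15 | 1,3-dimethoxy-2-[4-methoxy-2,6-bis(methoxymethoxy)phenyl]-1-(trimethylsilyloxy)buta-1,3-diene (ketene acetal geometry immaterial) | C=C(OC)C(=C(OC)O[Si](C)(C)C)c1c(OCOC)cc(OC)cc1OCOC | intermediate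
16 | 2-[4-(benzyloxy)phenyl]-5,7-dimethoxy-6-[4-methoxy-2,6-bis(methoxymethoxy)phenyl]-4a-(p-tolylsulfinyl)-5-(trimethylsilyloxy)-4a,5,8,8a-tetrahydro-4H-chromen-4-one (racemic, relative configuration shown: sulfinyl group and 8a-H cis; epimers at C5 and S) | COC1=C(c2c(OCOC)cc(OC)cc2OCOC)C(OC)(O[Si](C)(C)C)[C@@]2(S(=O)c3ccc(C)cc3)C(=O)C=C(c3ccc(OCc4ccccc4)cc3)O[C@H]2C1 | intermediate (not isolated)
17 | 4'-benzyloxy-5-hydroxy-7-methoxy-6-[4-methoxy-2,6-bis(methoxymethoxy)phenyl]flavone | COc1cc2oc(-c3ccc(OCc4ccccc4)cc3)cc(=O)c2c(O)c1-c1c(OCOC)cc(OC)cc1OCOC | intermediate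
18 | 4'-benzyloxy-6-(2,6-dihydroxy-4-methoxyphenyl)-5-hydroxy-7-methoxyflavone | COc1cc2oc(-c3ccc(OCc4ccccc4)cc3)cc(=O)c2c(O)c1-c1c(O)cc(OC)cc1O | intermediate
19 | 6-(3-acetyl-2,6-dihydroxy-4-methoxyphenyl)-4'-benzyloxy-5-hydroxy-7-methoxyflavone (racemic axis) | COc1cc2oc(-c3ccc(OCc4ccccc4)cc3)cc(=O)c2c(O)c1-c1c(O)c(C(C)=O)c(OC)cc1O | intermediate
20 | 4-methoxybenzoyl chloride | COc1ccc(cc1)C(=O)Cl | starting material
21 | 1-[3-(4'-benzyloxy-5-hydroxy-7-methoxyflavon-6-yl)-2,4-dihydroxy-6-methoxyphenyl]-3-(4-methoxyphenyl)propane-1,3-dione (racemic axis) | COc1cc2oc(-c3ccc(OCc4ccccc4)cc3)cc(=O)c2c(O)c1-c1c(O)c(C(=O)CC(=O)c2ccc(OC)cc2)c(OC)cc1O | intermediate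
22 | 4'''-benzyloxy-5'',7-dihydroxy-4',5,7''-trimethoxy-8,6''-biflavone (racemic axis) | COc1ccc(-c2cc(=O)c3c(OC)cc(O)c(-c4c(OC)cc5oc(-c6ccc(OCc7ccccc7)cc6)cc(=O)c5c4O)c3o2)cc1 | intermediate
23 | 4''',5,5'',7-tetrahydroxy-4',7''-dimethoxy-8,6''-biflavone, CNP0253922.0 (racemic axis) | COc1ccc(-c2cc(=O)c3c(O)cc(O)c(-c4c(OC)cc5oc(-c6ccc(O)cc6)cc(=O)c5c4O)c3o2)cc1 | target

Total step count: 16
Longest linear sequence: 13 steps (steps 4–16); steps 1–3 form the convergent branch.

Steps most likely to fail

Step 11.
- What may go wrong: the pyranone may be too poor a 2π partner for so shielded a diene, so that the diene is consumed by protodesilylation. Alternatively the first C–C bond may form and the pyranone ring then open by retro-oxa-Michael cleavage before C4a''–C5'' can close.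
- Fallback (known chemistry, Suzuki–Miyaura biaryl coupling), setting out from 8: lithiation as in step 5 and quenching with 2-isopropoxy-4,4,5,5-tetramethyl-1,3,2-dioxaborolane should give 2-[4-methoxy-2,6-bis(methoxymethoxy)phenyl]-4,4,5,5-tetramethyl-1,3,2-dioxaborolane F1. Commercial genkwanin is benzylated at its unchelated 4'-OH (BnBr, K2CO3, acetone) to 4'-O-benzylgenkwanin F2. This is iodinated at C6 with BnMe3N·ICl2 and CaCO3 in CH2Cl2/MeOH to 4'-O-benzyl-6-iodogenkwanin F3, then protected (MOMCl, NaH, DMF) as 4'-O-benzyl-6-iodo-5-O-(methoxymethyl)genkwanin F4. Coupling of the boronate and the iodide uses Pd2(dba)3, 2-dicyclohexylphosphino-2',6'-dimethoxybiphenyl and K3PO4 in toluene/H2O at 100 °C, a catalyst type made for tetra-ortho-substituted biaryls. It should give the 5-O-methoxymethyl ether of 17 F5, and the HCl/MeOH treatment of step 12 brings this back to the route at 18.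

Step 13.
- What may go wrong: the acylation may not stop cleanly. A second acetyl group may enter at C6, the new methyl ketone may itself be acetylated, or hot BF3 may strip the benzyl ether.
- Fallback (thermal Mentzer pyrone condensation instead of stepwise ring C construction), setting out from 18: this is heated neat with ethyl 3-(4-methoxyphenyl)-3-oxopropanoate at 200–240 °C (microwave or sealed tube). The aroylketene formed by loss of ethanol C-acylates either of the equivalent carbons of the phloroglucinol-type ring, and the neighbouring hydroxyl closes on the aryl ketone. The route is rejoined at 22, steps 13–15 are bypassed, and no compound outside the list is made.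

Step 14.
- What may go wrong: the polylithiated substrate may precipitate, and O-aroylation of the phenoxides may then outrun C-acylation of the enolate.
- Fallback (chalcone route instead of acylation), setting out from 19: Claisen–Schmidt condensation with 4-methoxybenzaldehyde (KOH, EtOH, rt), in which the potassium phenoxides stay dissolved, should give (E)-1-[3-(4'-benzyloxy-5-hydroxy-7-methoxyflavon-6-yl)-2,4-dihydroxy-6-methoxyphenyl]-3-(4-methoxyphenyl)prop-2-en-1-one F6. Oxidative cyclisation with I2 (cat.) in DMSO at 120 °C (oxa-Michael closure by C8a–OH, then dehydrogenation) comes back to the route at 22.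

Further compounds
F1 | step 11 | 2-[4-methoxy-2,6-bis(methoxymethoxy)phenyl]-4,4,5,5-tetramethyl-1,3,2-dioxaborolane | COCOc1cc(OC)cc(OCOC)c1B1OC(C)(C)C(C)(C)O1
F2 | step 11 | 4'-O-benzylgenkwanin | COc1cc(O)c2c(=O)cc(-c3ccc(OCc4ccccc4)cc3)oc2c1
F3 | step 11 | 4'-O-benzyl-6-iodogenkwanin | COc1cc2oc(-c3ccc(OCc4ccccc4)cc3)cc(=O)c2c(O)c1I
F4 | step 11 | 4'-O-benzyl-6-iodo-5-O-(methoxymethyl)genkwanin | COCOc1c(I)c(OC)cc2oc(-c3ccc(OCc4ccccc4)cc3)cc(=O)c12
F5 | step 11 | 5-O-methoxymethyl ether of 17 | COCOc1c(-c2c(OCOC)cc(OC)cc2OCOC)c(OC)cc2oc(-c3ccc(OCc4ccccc4)cc3)cc(=O)c12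
F0 | step 13 | none | none
F6 | step 14 | (E)-1-[3-(4'-benzyloxy-5-hydroxy-7-methoxyflavon-6-yl)-2,4-dihydroxy-6-methoxyphenyl]-3-(4-methoxyphenyl)prop-2-en-1-one | COc1ccc(/C=C/C(=O)c2c(OC)cc(O)c(-c3c(OC)cc4oc(-c5ccc(OCc6ccccc6)cc5)cc(=O)c4c3O)c2O)cc1
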